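A one-step picture would have me read a single rate law off four runs and carry it into four vessels, so I asked first what the rate followed.

| setting | amber | grey | green | red | noon | winter | summer | dawn |
|---|---|---|---|---|---|---|---|---|
| substrate | 0.085 M | 0.085 M | 0.085 M | 0.043 M | 0.085 M | 0.085 M | 0.085 M | 0.085 M (fed, over 2.00 h) |
| coupling partner | 0.34 M | 0.48 M | 0.75 M | 0.34 M | 0.340 M | 0.340 M | 0.340 M (fed, over 2.00 h) | 0.340 M |
| free catalyst | 0.43 mM | 0.43 mM | 0.43 mM | 0.43 mM | 0.43 mM | 0.43 mM | 0.43 mM | 0.43 mM |
| remark | run made earlier | run made earlier | run made earlier | run made earlier | a closed flask charged with all of it at once and left for 2.5 h | one stirred flow tank at steady state, fed with the mixture as stated, mean residence time 2.5 h | a stirred flask in which coupling partner is dosed at a steady rate over 2.00 h without added volume, worked up at 2.5 h | all but substrate at the start; substrate goes in evenly over 2.00 h, the run ends at 2.5 h |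
| time |  |  |  |  | 2.5 h |  | 2.5 h | 2.5 h |

- amber (time / h: product / %, substrate / %): 0.200: 4.8, 94.6; 0.667: 14.5, 84.6; 1.33: 26.5, 73.5; 2.00: 36.5, 63.1; 2.50: 44.8, 55.0
- grey (time / h: product / %, substrate / %): 0.500: 15.3, 84.3; 1.00: 27.0, 72.6; 1.50: 38.3, 61.1; 2.00: 49.0, 50.9; 2.50: 59.4, 40.3
- green (time / h: product / %, substrate / %): 0.500: 20.5, 78.4; 1.00: 38.5, 61.5; 1.50: 54.1, 46.1; 2.00: 68.5, 31.4; 2.50: 81.6, 18.6
- red (time / h: product / %, substrate / %): 0.200: 9.2, 90.1; 0.417: 17.8, 81.3; 0.667: 27.0, 72.4; 1.33: 48.6, 50.7; 2.50: 80.5, 19.0

(readings scatter by 0.3 percentage points)

* order of the set-ups by the amount of product at the outlet or at the end, in percent of the substrate put in, highest first (noon / winter / summer / dawn)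
* amount of product at the outlet or at the end, in percent of the substrate put in, noon
* amount of product at the outlet or at the end, in percent of the substrate put in, winter
* amount of product at the outlet or at the end, in percent of the substrate put in, summer
* amount of product at the outlet or at the end, in percent of the substrate put in, dawn

Over its first reading the red run made 0.0198 M/h and the amber run 0.0204 M/h, although red held half the substrate, so over those first readings the rate read close to zero order in substrate. The grey and green runs, with more coupling partner, ended higher than amber. Amber's rate fell, and its late stretch from 1.33 h to 2.50 h read 0.156 /h of the charge against 0.240 /h at the start. Winter's stirred tank at steady state holds one unchanging mixture, so for my estimate I let winter run at amber's late rate. Amber gave 0.460 /M/h as its late rate of product divided by its charge of coupling partner, which I called the pull. Pull times charge times residence time gave me 39.1 % for winter, 3.1 percentage points above the forecast.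

The forecast gave noon 44.6 %, winter 36 %, summer 25.6 % and dawn 38.5 %, in the order noon > dawn > winter > summer, on the reading “Rate falls with time identically in amber, grey and green”.

The flasks gave noon 44.5 %, winter 41.9 %, summer 29.7 % and dawn 39.2 %, in the order noon > winter > dawn > summer.

    substrate + free catalyst → catalyst intermediate A (k = 193 /M/min)
    coupling partner + catalyst intermediate A → catalyst intermediate B (k = 3.22 /M/min)
    catalyst intermediate B → free catalyst + product (k = 6.62 /min)
    coupling partner ⇌ dormant form (K = 0.660, k = 0.0167 /min)

Winter's 41.9 % stood 2.8 points above my estimate. Winter's tank held 0.200 M of coupling partner everywhere, against 0.180 M unbound in noon at 2.50 h. Winter's own pull came to 0.492 /M/h against amber's 0.460 /M/h. Summer, with its dosing, reached 0.759 of pull times charge times time. That same factor, for a neighbour like summer charged with 0.20 M of coupling partner, gives 17.5 %. That neighbour ended at 18.3 %, with 57 % of its coupling partner unbound.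

The runs were computed with constants of no real substance; noise was put on by code.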